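**Plan**

- Retrosynthesis: the methyl ester is traced back to a silyl-protected C1 alcohol, and the enyne is cut at C11–C12 (Sonogashira), leaving a 1,2-dioxane with a pentynyl stub.
- The ring is then cut at C4–C5 after adding a C4=C5 double bond. In the ring O1–O2–C6–C5–C4–C3 this is the only bond joining two carbons that carry no oxygen, so both C–O bonds and the O–O bond can already exist in an open-chain bis-allylic peroxyketal.
- That peroxyketal is cut at C6–O2 (ketal exchange with an allylic hydroperoxide) and at C3–O1 (SN2 of a masked hydroperoxide on a secondary mesylate). Both vinyl groups travel as 2-(phenylselanyl)ethyl groups, and each is unveiled before it can meet a free hydroperoxide for long.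
- Forward: C3 fragment from but-3-en-1-ol, ketal fragment from 5-chloropent-1-yne, peroxyketal, metathesis closing the only ring, diimide, desilylation, C6 equilibration, Sonogashira, oxidation, esterification.
- Stereochemistry: C3 comes from the hydrolytic kinetic resolution of the epoxide followed by one SN2 inversion; C6 is set by acid equilibration to the chair with axial methoxy; the E alkene comes from a Takai olefination.

Key step: step 16

Assumptions: N-methoxy-N-methylprop-2-enamide is treated as a catalogue compound (otherwise one acylation from acryloyl chloride), and the (S,S) cobalt–salen catalyst is taken to hydrolyse the R epoxide, as it does for other alkyl-substituted oxiranes, so that the S epoxide is recovered; were the sense the reverse, the enantiomeric catalyst would be used.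

**Step 1**
Reactants: 1 but-3-en-1-ol
Product: 2 tert-butyl(but-3-en-1-yloxy)diphenylsilane
Conditions: TBDPSCl, imidazole, CH2Cl2, 0 °C → rt
Reagents that add atoms: tert-butyl(chloro)diphenylsilane, CC(C)(C)[Si](Cl)(c1ccccc1)c1ccccc1
Why: Silylation of a primary alcohol gives an ether that should survive peracid, organolithium, hydroxide, mild acid and ruthenium and is removed late by fluoride.

**Step 2**
Reactants: 2 tert-butyl(but-3-en-1-yloxy)diphenylsilane
Product: 3 rac-tert-butyl[2-(oxiran-2-yl)ethoxy]diphenylsilane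
Conditions: mCPBA, NaHCO3, CH2Cl2, 0 °C → rt
Reagents that add atoms: 3-chloroperbenzoic acid, OOC(=O)c1cccc(Cl)c1
Why: Prilezhaev epoxidation of a terminal alkene is routine and the silyl ether is inert to the buffered peracid.

**Step 3**
Reactants: 3 rac-tert-butyl[2-(oxiran-2-yl)ethoxy]diphenylsilane
Product: 4 tert-butyl{2-[(2S)-oxiran-2-yl]ethoxy}diphenylsilane
Conditions: (S,S)-(salen)Co(OAc) [salen = N,N'-bis(3,5-di-tert-butylsalicylidene)cyclohexane-1,2-diamine dianion] (0.5 mol %), H2O (0.55 equiv), THF, 0 °C → rt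
Reagents that add atoms: none
Why: Jacobsen hydrolytic kinetic resolution should hydrolyse the R epoxide to the diol and leave the S epoxide, which fixes the configuration from which C3 is derived.

**Step 4**
Reactants: 5 diphenyl diselenide
Product: 7 bis(phenylselanyl)methane, via sodium benzeneselenolate 6 (not isolated)
Conditions: NaBH4, EtOH, 0 °C; then CH2Br2, rt
Reagents that add atoms: dibromomethane, BrCBr
Why: Borohydride cleaves the Se–Se bond and the soft selenolate displaces both bromides of dibromomethane (double SN2) to give the selenoacetal.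

**Step 5**
Reactants: 7 bis(phenylselanyl)methane; 4 tert-butyl{2-[(2S)-oxiran-2-yl]ethoxy}diphenylsilane
Product: 9 (3S)-1-(tert-butyldiphenylsilyloxy)-5-(phenylselanyl)pentan-3-ol, via (phenylselanyl)methyllithium 8 (not isolated)
Conditions: n-BuLi, THF, −78 °C; then 4, −78 → 0 °C
Reagents that add atoms: none
Why: Selenium–lithium exchange of the selenoacetal gives the α-selanyl carbanion, which opens the terminal epoxide at its CH2 carbon (SN2), so the carbinol configuration is untouched and the future vinyl group arrives as a 2-(phenylselanyl)ethyl arm.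

**Step 6**
Reactants: 9 (3S)-1-(tert-butyldiphenylsilyloxy)-5-(phenylselanyl)pentan-3-ol
Product: 10 (3S)-1-(tert-butyldiphenylsilyloxy)-5-(phenylselanyl)pentan-3-yl methanesulfonate
Conditions: MsCl, Et3N, CH2Cl2, 0 °C
Reagents that add atoms: methanesulfonyl chloride, CS(=O)(=O)Cl
Why: Mesylation of a secondary alcohol proceeds with retention at carbon and gives a non-allylic leaving group that cannot ionise or rearrange.

**Step 7**
Reactants: 11 2,3-dimethylbut-2-ene
Product: 12 2-hydroperoxy-2-methoxypropane
Conditions: O3, CH2Cl2/MeOH, −78 °C; used as a cold solution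
Reagents that add atoms: ozone, [O-][O+]=O; methanol, CO
Why: Ozonolysis in methanol traps the carbonyl oxide as the α-methoxy hydroperoxide (Criegee mechanism), a hydrogen peroxide equivalent that alkylates only once and is removed by mild acid.

**Step 8**
Reactants: 10 (3S)-1-(tert-butyldiphenylsilyloxy)-5-(phenylselanyl)pentan-3-yl methanesulfonate; 12 2-hydroperoxy-2-methoxypropane
Product: 13 tert-butyl{[(3R)-3-[(2-methoxypropan-2-yl)peroxy]-5-(phenylselanyl)pentyl]oxy}diphenylsilane
Conditions: CsOH·H2O, DMF, 0 °C → rt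
Reagents that add atoms: none
Why: SN2 displacement of the secondary mesylate by the cesium peroxide anion goes with inversion and sets the R peroxide carbon (C3 of the target), while full deprotonation means the selenide meets only the non-oxidising anion.

**Step 9**
Reactants: 13 tert-butyl{[(3R)-3-[(2-methoxypropan-2-yl)peroxy]-5-(phenylselanyl)pentyl]oxy}diphenylsilane
Product: 15 tert-butyl{[(3R)-3-[(2-methoxypropan-2-yl)peroxy]pent-4-en-1-yl]oxy}diphenylsilane, via selenoxide 14 (not isolated)
Conditions: 30 % H2O2, pyridine, CH2Cl2, 0 °C → rt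
Reagents that add atoms: none
Why: Selenoxide syn-elimination toward the only β-carbon gives the allylic peroxide, as in the known conversion of γ-oxygenated selenides into allylic alcohols, and removes selenium before any free hydroperoxide is generated on this fragment; pyridine protects the acid-labile perketal.

**Step 10**
Reactants: 16 5-chloropent-1-yne
Product: 18 (5-chloropent-1-yn-1-yl)tri(propan-2-yl)silane, via lithium acetylide 17 (not isolated)
Conditions: n-BuLi, THF, −78 °C; then i-Pr3SiCl, −78 °C → rt
Reagents that add atoms: chlorotri(propan-2-yl)silane, CC(C)[Si](Cl)(C(C)C)C(C)C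
Why: Deprotonation of the terminal alkyne is much faster than attack on the primary chloride, and the bulky silyl cap later shields the alkyne from the Grignard reagent, ruthenium and diimide.

**Step 11**
Reactants: 5 diphenyl diselenide; 19 N-methoxy-N-methylprop-2-enamide
Product: 21 N-methoxy-N-methyl-3-(phenylselanyl)propanamide, via benzeneselenol 20 (not isolated)
Conditions: 50 % aq. H3PO2, THF, reflux under argon until colourless; cool; then 19, rt → 40 °C
Reagents that add atoms: none
Why: Hypophosphorous acid reduces the Se–Se bond to the free selenol, a soft nucleophile that adds to the acrylamide in a conjugate sense without added base (selena-Michael addition) and so places selenium β to the future ketone carbon.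

**Step 12**
Reactants: 18 (5-chloropent-1-yn-1-yl)tri(propan-2-yl)silane; 21 N-methoxy-N-methyl-3-(phenylselanyl)propanamide
Product: 23 1-(phenylselanyl)-8-(triisopropylsilyl)oct-7-yn-3-one, via Grignard reagent 22 (not isolated)
Conditions: Mg, I2 (cat.), THF, reflux; then 21, THF, 0 °C; aq. NH4Cl
Reagents that add atoms: none
Why: In the Weinreb ketone synthesis the chelated tetrahedral adduct stops at the ketone stage, and neither the silylalkyne nor the alkyl aryl selenide reacts with an alkylmagnesium chloride.

**Step 13**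
Reactants: 23 1-(phenylselanyl)-8-(triisopropylsilyl)oct-7-yn-3-one
Product: 24 3,3-dimethoxy-1-(phenylselanyl)-8-(triisopropylsilyl)oct-7-yne
Conditions: HC(OMe)3, MeOH, TsOH·H2O (cat.), rt
Reagents that add atoms: trimethyl orthoformate, COC(OC)OC; methanol, CO
Why: Acid-catalysed ketalisation driven by the orthoformate as water scavenger gives the dimethyl ketal, whose oxocarbenium ion has no conjugated alkene that could divert a nucleophile.

**Step 14**
Reactants: 15 tert-butyl{[(3R)-3-[(2-methoxypropan-2-yl)peroxy]pent-4-en-1-yl]oxy}diphenylsilane; 24 3,3-dimethoxy-1-(phenylselanyl)-8-(triisopropylsilyl)oct-7-yne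
Product: 26 (3R)-5-(tert-butyldiphenylsilyloxy)pent-1-en-3-yl 3-methoxy-1-(phenylselanyl)-8-(triisopropylsilyl)oct-7-yn-3-yl peroxide as both ketal epimers, via allylic hydroperoxide 25 (not isolated)
Conditions: 15, PPTS (cat.), MeOH, 0 °C; concentrate; then 24 (2 equiv), PPTS (cat.), 5 Å molecular sieves, CH2Cl2, 0 °C
Reagents that add atoms: none
Why: Methanolysis frees the allylic hydroperoxide, which then replaces one methoxy group of the ketal through its oxocarbenium ion (acid-catalysed perketal exchange, the reaction used to protect hydroperoxides with 2,2-dimethoxypropane); excess ketal and sieves that take up methanol drive it, the exchange at 0 °C should outrun bimolecular oxidation of the selenide, and the ketal carbon forms without control as both epimers.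

**Step 15**
Reactants: 26 (3R)-5-(tert-butyldiphenylsilyloxy)pent-1-en-3-yl 3-methoxy-1-(phenylselanyl)-8-(triisopropylsilyl)oct-7-yn-3-yl peroxide
Product: 28 (3R)-5-(tert-butyldiphenylsilyloxy)pent-1-en-3-yl 3-methoxy-8-(triisopropylsilyl)oct-1-en-7-yn-3-yl peroxide as both ketal epimers, via selenoxide 27 (not isolated)
Conditions: 30 % H2O2, pyridine, CH2Cl2, 0 °C → rt
Reagents that add atoms: none
Why: Selenoxide syn-elimination can only run toward the CH2 next to the quaternary ketal carbon and so gives the second vinyl group under neutral buffered conditions that spare the O–O bond and the mixed ketal.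

**Step 16**
Reactants: 28 (3R)-5-(tert-butyldiphenylsilyloxy)pent-1-en-3-yl 3-methoxy-8-(triisopropylsilyl)oct-1-en-7-yn-3-yl peroxide
Product: 29 (3R)-3-[2-(tert-butyldiphenylsilyloxy)ethyl]-6-methoxy-6-[5-(triisopropylsilyl)pent-4-yn-1-yl]-3,6-dihydro-1,2-dioxine (both C6 epimers)
Conditions: (H2IMes)Cl2Ru=CH(C6H4-2-O-i-Pr), the second-generation Hoveyda–Grubbs catalyst (5 mol %), CH2Cl2 (0.005 M), 40 °C, argon sparge
Reagents that add atoms: none
Why: The catalyst should initiate on the less hindered vinyl group at C3, and the resulting alkylidene undergoes [2+2] cycloaddition with the vinyl group on the quaternary ketal carbon followed by cycloreversion, releasing ethene and forming the C4=C5 bond. The closest known reaction type is ruthenium-catalysed ring-closing metathesis of bis-allylic ethers to 3,6-dihydro-2H-pyrans, and dialkyl peroxides are known to survive ruthenium alkylidenes. The six-membered 3,6-dihydro-1,2-dioxine closes by joining two terminal alkenes held four atoms apart across the C–O–O–C unit, and the ring enforces the cis alkene. No stereocentre is created: C3 is carried through unchanged and C6 remains an epimeric pair that is corrected later. The step needs chemoselectivity for the two monosubstituted alkenes over the alkyne and the O–O bond, which the bulky triisopropylsilyl cap and a phosphine-free catalyst (no liberated PCy3 to reduce the peroxide) should secure. High dilution, the gauche peroxide geometry and geminal substitution at C6 should favour cyclisation over oligomerisation.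

**Step 17**
Reactants: 29 (3R)-3-[2-(tert-butyldiphenylsilyloxy)ethyl]-6-methoxy-6-[5-(triisopropylsilyl)pent-4-yn-1-yl]-3,6-dihydro-1,2-dioxine
Product: 30 (3S)-3-[2-(tert-butyldiphenylsilyloxy)ethyl]-6-methoxy-6-[5-(triisopropylsilyl)pent-4-yn-1-yl]-1,2-dioxane (both C6 epimers)
Conditions: KO2C–N=N–CO2K, AcOH, CH2Cl2, 0 °C → rt
Reagents that add atoms: none
Why: Diimide transfers two hydrogens concertedly to the cis ring alkene without cleaving the O–O bond, the established way to saturate unsaturated cyclic peroxides, and the hindered silylalkyne is not reduced (the descriptor at C3 changes only because the ring carbon loses priority).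

**Step 18**
Reactants: 30 (3S)-3-[2-(tert-butyldiphenylsilyloxy)ethyl]-6-methoxy-6-[5-(triisopropylsilyl)pent-4-yn-1-yl]-1,2-dioxane
Product: 31 2-[(3S)-6-methoxy-6-(pent-4-yn-1-yl)-1,2-dioxan-3-yl]ethan-1-ol (both C6 epimers)
Conditions: Bu4NF, THF, 0 °C → rt
Reagents that add atoms: none
Why: Fluoride cleaves both the silyl ether and the C(sp)–Si bond in one operation, and the saturated dioxane no longer has an allylic C–H next to the peroxide that a mild base could remove.

**Step 19**
Reactants: 31 2-[(3S)-6-methoxy-6-(pent-4-yn-1-yl)-1,2-dioxan-3-yl]ethan-1-ol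
Product: 32 2-[(3S,6R)-6-methoxy-6-(pent-4-yn-1-yl)-1,2-dioxan-3-yl]ethan-1-ol
Conditions: TsOH·H2O (cat.), MeOH, rt; chromatography, minor epimer resubmitted
Reagents that add atoms: methanol, CO
Why: Acid ionises the peroxyketal to a cyclic peroxycarbenium ion that re-adds methanol, so the mixture should settle on the chair with axial methoxy (anomeric effect) and both carbon substituents equatorial, which is the 3S,6R isomer.

**Step 20**
Reactants: 33 dec-9-en-1-ol
Product: 34 dec-9-enal
Conditions: TEMPO (10 mol %), PhI(OAc)2, CH2Cl2, rt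
Reagents that add atoms: none
Why: Oxoammonium oxidation stops at the aldehyde in the absence of water and leaves the terminal alkene alone.

**Step 21**
Reactants: 34 dec-9-enal
Product: 35 (1E)-1-iodoundeca-1,10-diene
Conditions: CHI3, CrCl2, THF, 0 °C → rt
Reagents that add atoms: iodoform, IC(I)I
Why: Takai olefination converts an aliphatic aldehyde into the one-carbon-extended vinyl iodide with a preference for the E isomer through anti elimination from the geminal dichromium adduct.

**Step 22**
Reactants: 32 2-[(3S,6R)-6-methoxy-6-(pent-4-yn-1-yl)-1,2-dioxan-3-yl]ethan-1-ol; 35 (1E)-1-iodoundeca-1,10-diene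
Product: 36 2-[(3S,6R)-6-[(6E)-hexadeca-6,15-dien-4-yn-1-yl]-6-methoxy-1,2-dioxan-3-yl]ethan-1-ol
Conditions: Pd(PPh3)4 (5 mol %), CuI (10 mol %), i-Pr2NH, THF, rt
Reagents that add atoms: none
Why: Sonogashira coupling of a terminal alkyne with an E vinyl iodide retains the alkene geometry at room temperature, and palladium/copper couplings of this kind have been run on 1,2-dioxanes; coupling before the ester is made avoids a base-sensitive β-peroxy ester under amine.

**Step 23**
Reactants: 36 2-[(3S,6R)-6-[(6E)-hexadeca-6,15-dien-4-yn-1-yl]-6-methoxy-1,2-dioxan-3-yl]ethan-1-ol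
Product: 38 2-[(3S,6R)-6-[(6E)-hexadeca-6,15-dien-4-yn-1-yl]-6-methoxy-1,2-dioxan-3-yl]acetic acid, via aldehyde 37 (not isolated)
Conditions: TEMPO (20 mol %), PhI(OAc)2 (2.2 equiv), MeCN/H2O (1:1), rt
Reagents that add atoms: water, O
Why: Oxoammonium oxidation in aqueous acetonitrile takes the primary alcohol through the aldehyde hydrate to the acid under near-neutral conditions that spare the enyne, the terminal alkene, the peroxide and the ketal.

**Step 24**
Reactants: 38 2-[(3S,6R)-6-[(6E)-hexadeca-6,15-dien-4-yn-1-yl]-6-methoxy-1,2-dioxan-3-yl]acetic acid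
Product: 39 methyl 2-[(3S,6R)-6-[(6E)-hexadeca-6,15-dien-4-yn-1-yl]-6-methoxy-1,2-dioxan-3-yl]acetate
Conditions: Me3SiCHN2, MeOH/toluene, 0 °C
Reagents that add atoms: (trimethylsilyl)diazomethane, C[Si](C)(C)C=[N+]=[N-]
Why: Methylation of the carboxylic acid with the diazo reagent needs no base, so the β-peroxy ester is not exposed to conditions that could trigger elimination.

**Compound list**

1 | but-3-en-1-ol | C=CCCO | starting material
2 | tert-butyl(but-3-en-1-yloxy)diphenylsilane | C=CCCO[Si](c1ccccc1)(c1ccccc1)C(C)(C)C | intermediate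
3 | rac-tert-butyl[2-(oxiran-2-yl)ethoxy]diphenylsilane | CC(C)(C)[Si](c1ccccc1)(c1ccccc1)OCCC1CO1 | intermediate
4 | tert-butyl{2-[(2S)-oxiran-2-yl]ethoxy}diphenylsilane | CC(C)(C)[Si](c1ccccc1)(c1ccccc1)OCC[C@H]1CO1 | intermediate
5 | diphenyl diselenide | c1ccc(cc1)[Se][Se]c1ccccc1 | starting material
6 | sodium benzeneselenolate | [Na+].[Se-]c1ccccc1 | intermediate (not isolated)
7 | bis(phenylselanyl)methane | c1ccc(cc1)[Se]C[Se]c1ccccc1 | intermediate
8 | (phenylselanyl)methyllithium | [Li]C[Se]c1ccccc1 | intermediate (not isolated)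
9 | (3S)-1-(tert-butyldiphenylsilyloxy)-5-(phenylselanyl)pentan-3-ol | CC(C)(C)[Si](c1ccccc1)(c1ccccc1)OCC[C@H](O)CC[Se]c1ccccc1 | intermediate
10 | (3S)-1-(tert-butyldiphenylsilyloxy)-5-(phenylselanyl)pentan-3-yl methanesulfonate | CC(C)(C)[Si](c1ccccc1)(c1ccccc1)OCC[C@H](OS(C)(=O)=O)CC[Se]c1ccccc1 | intermediate
11 | 2,3-dimethylbut-2-ene | CC(C)=C(C)C | starting material
12 | 2-hydroperoxy-2-methoxypropane | COC(C)(C)OO | intermediate
13 | tert-butyl{[(3R)-3-[(2-methoxypropan-2-yl)peroxy]-5-(phenylselanyl)pentyl]oxy}diphenylsilane | CC(C)(C)[Si](c1ccccc1)(c1ccccc1)OCC[C@@H](OOC(C)(C)OC)CC[Se]c1ccccc1 | intermediate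
14 | Se-oxide of 13 (either configuration at selenium) | CC(C)(C)[Si](c1ccccc1)(c1ccccc1)OCC[C@@H](OOC(C)(C)OC)CC[Se](=O)c1ccccc1 | intermediate (not isolated)
15 | tert-butyl{[(3R)-3-[(2-methoxypropan-2-yl)peroxy]pent-4-en-1-yl]oxy}diphenylsilane | CC(C)(C)[Si](c1ccccc1)(c1ccccc1)OCC[C@@H](OOC(C)(C)OC)C=C | intermediate
16 | 5-chloropent-1-yne | C#CCCCCl | starting material
17 | (5-chloropent-1-yn-1-yl)lithium | [Li]C#CCCCCl | intermediate (not isolated)
18 | (5-chloropent-1-yn-1-yl)tri(propan-2-yl)silane | ClCCCC#C[Si](C(C)C)(C(C)C)C(C)C | intermediate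
19 | N-methoxy-N-methylprop-2-enamide | C=CC(=O)N(C)OC | starting material
20 | benzeneselenol | [SeH]c1ccccc1 | intermediate (not isolated)
21 | N-methoxy-N-methyl-3-(phenylselanyl)propanamide | CON(C)C(=O)CC[Se]c1ccccc1 | intermediate
22 | [5-(triisopropylsilyl)pent-4-yn-1-yl]magnesium chloride | Cl[Mg]CCCC#C[Si](C(C)C)(C(C)C)C(C)C | intermediate (not isolated)
23 | 1-(phenylselanyl)-8-(triisopropylsilyl)oct-7-yn-3-one | O=C(CC[Se]c1ccccc1)CCCC#C[Si](C(C)C)(C(C)C)C(C)C | intermediate
24 | 3,3-dimethoxy-1-(phenylselanyl)-8-(triisopropylsilyl)oct-7-yne | COC(CC[Se]c1ccccc1)(OC)CCCC#C[Si](C(C)C)(C(C)C)C(C)C | intermediate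
25 | (3R)-5-(tert-butyldiphenylsilyloxy)pent-1-en-3-yl hydroperoxide | CC(C)(C)[Si](c1ccccc1)(c1ccccc1)OCC[C@@H](OO)C=C | intermediate (not isolated)
26 | (3R)-5-(tert-butyldiphenylsilyloxy)pent-1-en-3-yl 3-methoxy-1-(phenylselanyl)-8-(triisopropylsilyl)oct-7-yn-3-yl peroxide (both ketal epimers) | CC(C)[Si](C(C)C)(C(C)C)C#CCCCC(OC)(CC[Se]c1ccccc1)OO[C@@H](C=C)CCO[Si](c1ccccc1)(c1ccccc1)C(C)(C)C | intermediate
27 | Se-oxide of 26 | CC(C)[Si](C(C)C)(C(C)C)C#CCCCC(OC)(CC[Se](=O)c1ccccc1)OO[C@@H](C=C)CCO[Si](c1ccccc1)(c1ccccc1)C(C)(C)C | intermediate (not isolated)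
28 | (3R)-5-(tert-butyldiphenylsilyloxy)pent-1-en-3-yl 3-methoxy-8-(triisopropylsilyl)oct-1-en-7-yn-3-yl peroxide (both ketal epimers) | CC(C)[Si](C(C)C)(C(C)C)C#CCCCC(OC)(C=C)OO[C@@H](C=C)CCO[Si](c1ccccc1)(c1ccccc1)C(C)(C)C | intermediate
29 | (3R)-3-[2-(tert-butyldiphenylsilyloxy)ethyl]-6-methoxy-6-[5-(triisopropylsilyl)pent-4-yn-1-yl]-3,6-dihydro-1,2-dioxine (both C6 epimers) | CC(C)[Si](C(C)C)(C(C)C)C#CCCCC1(OC)C=C[C@@H](CCO[Si](c2ccccc2)(c2ccccc2)C(C)(C)C)OO1 | intermediate
30 | (3S)-3-[2-(tert-butyldiphenylsilyloxy)ethyl]-6-methoxy-6-[5-(triisopropylsilyl)pent-4-yn-1-yl]-1,2-dioxane (both C6 epimers) | CC(C)[Si](C(C)C)(C(C)C)C#CCCCC1(OC)CC[C@@H](CCO[Si](c2ccccc2)(c2ccccc2)C(C)(C)C)OO1 | intermediate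
31 | 2-[(3S)-6-methoxy-6-(pent-4-yn-1-yl)-1,2-dioxan-3-yl]ethan-1-ol (both C6 epimers) | C#CCCCC1(OC)CC[C@@H](CCO)OO1 | intermediate
32 | 2-[(3S,6R)-6-methoxy-6-(pent-4-yn-1-yl)-1,2-dioxan-3-yl]ethan-1-ol | C#CCCC[C@]1(OC)CC[C@@H](CCO)OO1 | intermediate
33 | dec-9-en-1-ol | C=CCCCCCCCCO | starting material
34 | dec-9-enal | C=CCCCCCCCC=O | intermediate
35 | (1E)-1-iodoundeca-1,10-diene | C=CCCCCCCC/C=C/I | intermediate
36 | 2-[(3S,6R)-6-[(6E)-hexadeca-6,15-dien-4-yn-1-yl]-6-methoxy-1,2-dioxan-3-yl]ethan-1-ol | C=CCCCCCCC/C=C/C#CCCC[C@]1(OC)CC[C@@H](CCO)OO1 | intermediate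
37 | 2-[(3S,6R)-6-[(6E)-hexadeca-6,15-dien-4-yn-1-yl]-6-methoxy-1,2-dioxan-3-yl]acetaldehyde | C=CCCCCCCC/C=C/C#CCCC[C@]1(OC)CC[C@@H](CC=O)OO1 | intermediate (not isolated)
38 | 2-[(3S,6R)-6-[(6E)-hexadeca-6,15-dien-4-yn-1-yl]-6-methoxy-1,2-dioxan-3-yl]acetic acid | C=CCCCCCCC/C=C/C#CCCC[C@]1(OC)CC[C@@H](CC(=O)O)OO1 | intermediate
39 | methyl 2-[(3S,6R)-6-[(6E)-hexadeca-6,15-dien-4-yn-1-yl]-6-methoxy-1,2-dioxan-3-yl]acetate | C=CCCCCCCC/C=C/C#CCCC[C@]1(OC)CC[C@@H](CC(=O)OC)OO1 | target

**Step count and risks**

Total steps: 24. Longest linear sequence: 16 steps (1, 2, 3, 5, 6, 8, 9, 14, 15, 16, 17, 18, 19, 22, 23, 24) from but-3-en-1-ol.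

Most likely to fail:

1. Step 16. Turnover at the vinyl group on the quaternary ketal carbon may be slow, so that oligomerisation wins, or ruthenium may cleave the O–O bond of the dihydrodioxine once it has formed. The fallback sets out from 15 and 23 and returns at 30. It keeps metathesis for the C4–C5 bond but closes the ring by peroxyketalisation at C6–O2. Ketone 23 is oxidised (H2O2, pyridine) and eliminates to the enone 8-(triisopropylsilyl)oct-1-en-7-yn-3-one F1. Cross-metathesis of 15 with F1 (same ruthenium catalyst) should give (7E,9R)-11-(tert-butyldiphenylsilyloxy)-9-[(2-methoxypropan-2-yl)peroxy]-1-(triisopropylsilyl)undec-7-en-1-yn-6-one F2. Diimide (KO2C–N=N–CO2K, AcOH) saturates the enone alkene to (9S)-11-(tert-butyldiphenylsilyloxy)-9-[(2-methoxypropan-2-yl)peroxy]-1-(triisopropylsilyl)undec-1-yn-6-one F3. TsOH in methanol then removes the perketal, and the freed hydroperoxide closes onto the ketone and is methylated under thermodynamic control to give 30.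

2. Step 14. The exchange may stall at equilibrium or run on to the bis-peroxyketal, while the hydroperoxide slowly oxidises the selenide. The fallback sets out from 24 (and 15) and returns at 26. It replaces the equilibrium exchange by an irreversible addition. Ketal 24 is converted (Me3SiOTf, i-Pr2NEt, CH2Cl2) into the methyl enol ether 3-methoxy-1-(phenylselanyl)-8-(triisopropylsilyl)oct-3-en-7-yne F4 (double-bond isomers all give the same oxocarbenium ion). Hydroperoxide 25, freed from 15 as before, is added to F4 with PPTS in CH2Cl2 at 0 °C to give 26 by Markovnikov addition without release of methanol.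

3. Step 15. Syn-elimination of the primary selenoxide next to the quaternary ketal carbon may be sluggish, with re-addition of selenenic acid to the vinyl groups or acid-induced loss of the mixed ketal. The fallback sets out from 24 (and 15) and returns at 28. Selenium is removed before the peroxide is present: 24 is oxidised (H2O2, pyridine, mild warming possible since no peroxide is at risk) to the vinyl ketal 3,3-dimethoxy-8-(triisopropylsilyl)oct-1-en-7-yne F5. Exchange of F5 with hydroperoxide 25 (PPTS, 5 Å sieves, CH2Cl2, −20 °C, kinetic attack at the ketal carbon) then gives 28 directly, and 26 is skipped.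

**Further compounds**

F1 | step 16 | 8-(triisopropylsilyl)oct-1-en-7-yn-3-one | C=CC(=O)CCCC#C[Si](C(C)C)(C(C)C)C(C)C
F2 | step 16 | (7E,9R)-11-(tert-butyldiphenylsilyloxy)-9-[(2-methoxypropan-2-yl)peroxy]-1-(triisopropylsilyl)undec-7-en-1-yn-6-one | CC(C)[Si](C(C)C)(C(C)C)C#CCCCC(=O)/C=C/[C@@H](CCO[Si](c1ccccc1)(c1ccccc1)C(C)(C)C)OOC(C)(C)OC
F3 | step 16 | (9S)-11-(tert-butyldiphenylsilyloxy)-9-[(2-methoxypropan-2-yl)peroxy]-1-(triisopropylsilyl)undec-1-yn-6-one | CC(C)[Si](C(C)C)(C(C)C)C#CCCCC(=O)CC[C@@H](CCO[Si](c1ccccc1)(c1ccccc1)C(C)(C)C)OOC(C)(C)OC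
F4 | step 14 | 3-methoxy-1-(phenylselanyl)-8-(triisopropylsilyl)oct-3-en-7-yne | COC(CC[Se]c1ccccc1)=CCCC#C[Si](C(C)C)(C(C)C)C(C)C
F5 | step 15 | 3,3-dimethoxy-8-(triisopropylsilyl)oct-1-en-7-yne | C=CC(OC)(OC)CCCC#C[Si](C(C)C)(C(C)C)C(C)C
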